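All runs come from a simulation with constants of no real substance, noise included.

The constants are hidden from me, so I work from the two earlier runs, in powers of ten.

| flask | substrate | gas phase | remark | time |
|---|---|---|---|---|
| alpha | 0.12 M | 13 mM (held) | run made earlier |  |
| eta | 1.5 M | 13 mM (held) | run made earlier |  |
| teal | 1.2 M | 13 mM (held) |  | 2.0 h |
| ochre | 0.080 M | 13 mM (held) |  | 2.0 h |
| red | 0.15 M | 13 mM (held) |  | 2.0 h |
| grey | 0.30 M | 13 mM (held) |  | 2.0 h |

| run | time / min | target / % |
|---|---|---|
| alpha | 15.0 | 6 |
| alpha | 30.0 | 13 |
| alpha | 50.0 | 16 |
| alpha | 60.0 | 17 |
| alpha | 80.0 | 21 |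
| eta | 8.00 | 0 |
| eta | 20.0 | 0 |
| eta | 40.0 | 4 |
| eta | 60.0 | 1 |
| eta | 80.0 | 2 |

(each reading ± 1.5 percentage points)

- a species is counted by the substrate in it: one side product counts as two
- at the start none of the gas is dissolved
- the numbers in the tables scatter with a standard deviation of 1.5 percentage points
- on the list of suspects stand: gas phase <-> dissolved gas; substrate + dissolved gas -> target; substrate + target -> side product; dissolved gas -> decomposed reagent; target <-> isomer of the product

1. the flasks by amount of target, in percent of the substrate charged, highest first, at 2.0 h (teal / ochre / red / grey)
2. the amount of target, in percent of the substrate charged of the flask you put first, at 2.0 h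
3. the amount of target, in percent of the substrate charged of the flask you put last, at 2.0 h

Alpha's last reading of target is 21%, and eta's last 3 readings average 2.33%. I call the slope the powers of ten of target fraction lost per power of ten of charge, and between these runs it reads 0.870. I take it to lie between zero, where the fraction stays as it is, and one, where the target amount stays as it is. At equal gas and equal time, a slope above zero ranks the flasks by charge, lowest first.

Going from alpha to ochre, slope zero gives a lower edge of 21% and slope one an upper edge of 31.5%. My reckoning with the read slope gives 29.9%. Going from eta to teal, the average at slope zero gives a lower edge of 2.33%. Eta's highest reading at slope one gives an upper edge of 5.00%, and the read slope gives 2.83%. Both runs stop at 80.0 min, short of the asked 2.0 h, and I let that pass.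

The forecast says “the most dilute flask wins”, and it gives ochre > red > grey > teal, with 26% and 2.3%. Its top lies inside my ochre bracket, below my reckoning, and its low sits on the lower edge for teal.

The flasks give ochre > red > grey > teal, with ochre at 24.7% and teal at 3.62%, both inside the brackets. Between these two flasks the slope comes to 0.710, against the 0.870 read earlier. gas phase ⇌ dissolved gas, rate k1*(csat - [dissolved gas]) (kL = 0.00500 s⁻¹); substrate + dissolved gas → target (k = 0.0107 M⁻¹ s⁻¹); substrate + target → side product (k = 0.00100 M⁻¹ s⁻¹); dissolved gas → decomposed reagent (k = 3.70 × 10⁻⁴ s⁻¹); target ⇌ isomer of the product (K = 1.63, k = 3.13 × 10⁻⁴ s⁻¹) A further flask is like teal but charged at 0.30 M: from teal's 3.62%, the slope 0.870 gives 12.1%, and that flask holds 15.0% of target.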